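**Retrosynthetic overview**

1. No ring is formed. Both benzene rings are bought intact: ring B as 4-bromo-2-hydroxybenzaldehyde (1), brominated to 3,4,5-tribromosalicylaldehyde (2); ring A as 2,4-dibromoanisole (3).
2. The target has no C–C bond outside the two rings, so the strategic bond is the diaryl ether C–O bond. It is cut so that both partners are innately nucleophilic: anisole carbon C6 of 3 and the phenol oxygen of 2.
3. Polarity reversal: C6–H of 3 is turned in the flask into an aryl(phenyl)-λ3-iodane (4), an aryl cation equivalent. The phenoxide of 2 captures it to give diaryl ether aldehyde 5, a formal one-pot C–H/O–H cross-coupling.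
4. The formyl group of 5 is the latent hydroxyl: Baeyer–Villiger (Dakin-type) oxidation via formate 6 gives target 7.

Assumption: the target has no stereogenic element (achiral, freely rotating diaryl ether), so no stereocontrol is needed.

**Route**

Step 1
Reactants: 1 4-bromo-2-hydroxybenzaldehyde
Product: 2 3,4,5-tribromo-2-hydroxybenzaldehyde
Conditions: Br2 (2.3 equiv), AcOH, rt → 50 °C
Reagents that add atoms: bromine, BrBr
Why: Electrophilic aromatic bromination directed by the phenol OH to its para (C5) and ortho (C3) positions, both meta to CHO, while C6 (meta to OH, ortho to CHO) stays untouched; no stereocentre is formed.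

Step 2
Reactants: 3 2,4-dibromo-1-methoxybenzene (2,4-dibromoanisole); 2 3,4,5-tribromo-2-hydroxybenzaldehyde
Product: 5 3,4,5-tribromo-2-(3,5-dibromo-2-methoxyphenoxy)benzaldehyde, via aryl(phenyl)iodonium triflate 4 (not isolated)
Conditions: 3 (1.1 equiv), PhI(OAc)2 (1.0 equiv), TfOH (2.0 equiv), CH2Cl2, 0 °C → rt; evaporate (toluene chase); then 2 (1.0 equiv), K2CO3 (4 equiv), MeCN, 60 °C
Reagents that add atoms: none
Why: TfOH-activated PhI(OAc)2 attacks 3 by electrophilic aromatic substitution at C6, the only free position ortho/para to OMe, giving diaryl-λ3-iodane 4 in which the formerly nucleophilic anisole carbon is an aryl cation equivalent, and the phenoxide of 2 then adds to trivalent iodine and ligand coupling (metal-free O-arylation with a diaryliodonium salt) transfers the more electron-poor, ortho-substituted dibromomethoxyphenyl group in preference to phenyl; no stereocentre is formed.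

Step 3
Reactants: 5 3,4,5-tribromo-2-(3,5-dibromo-2-methoxyphenoxy)benzaldehyde
Product: 7 3,4,5-tribromo-2-(3,5-dibromo-2-methoxyphenoxy)phenol, via aryl formate 6 (not isolated)
Conditions: mCPBA (1.5 equiv), CH2Cl2, 40 °C; then MeOH, Et3N (0.2 equiv), rt
Reagents that add atoms: mCPBA (3-chloroperoxybenzoic acid), OOC(=O)c1cccc(Cl)c1
Why: Baeyer–Villiger (Dakin-type) oxidation in which the aryl group, assisted by the ortho aryloxy lone pair, migrates in the Criegee adduct to give formate 6, which is methanolysed to the free phenol without touching the methyl ether or the C–Br bonds; no stereocentre is formed.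

**Compound list**

1 | 4-bromo-2-hydroxybenzaldehyde | O=Cc1ccc(Br)cc1O | starting material
2 | 3,4,5-tribromo-2-hydroxybenzaldehyde | O=Cc1cc(Br)c(Br)c(Br)c1O | intermediate
3 | 2,4-dibromo-1-methoxybenzene (2,4-dibromoanisole) | COc1ccc(Br)cc1Br | starting material
4 | (3,5-dibromo-2-methoxyphenyl)(phenyl)iodonium trifluoromethanesulfonate | COc1c(Br)cc(Br)cc1[I+]c1ccccc1.[O-]S(=O)(=O)C(F)(F)F | intermediate
5 | 3,4,5-tribromo-2-(3,5-dibromo-2-methoxyphenoxy)benzaldehyde | COc1c(Br)cc(Br)cc1Oc1c(C=O)cc(Br)c(Br)c1Br | intermediate
6 | 3,4,5-tribromo-2-(3,5-dibromo-2-methoxyphenoxy)phenyl formate | COc1c(Br)cc(Br)cc1Oc1c(OC=O)cc(Br)c(Br)c1Br | intermediate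
7 | 3,4,5-tribromo-2-(3,5-dibromo-2-methoxyphenoxy)phenol | COc1c(Br)cc(Br)cc1Oc1c(O)cc(Br)c(Br)c1Br | target

**Step count**

Total steps: 3. Longest linear sequence: 3 (1 → 2 → 5 → 7); 3 enters at step 2.

**Steps most likely to fail, with fallbacks**

Step 2 (highest risk). The C–H iodanation of the deactivated, crowded C6 of 3 may be slow or give electron-transfer side products. The triply ortho-flanked, weakly nucleophilic phenoxide of 2 may also couple poorly or pick up some phenyl. The fallback sets out from 3 and comes back at 5. Iodination of 3 with NIS/TfOH in CH2Cl2 puts iodine at C6 and gives 1,5-dibromo-3-iodo-2-methoxybenzene F2. Oxidation of F2 with mCPBA/TsOH·H2O in MeCN, followed by 1,3,5-trimethoxybenzene, gives the crystalline, isolable (3,5-dibromo-2-methoxyphenyl)(2,4,6-trimethoxyphenyl)iodonium 4-methylbenzenesulfonate F3. Its trimethoxyphenyl group is a non-transferable dummy. Purified F3 is then coupled with 2 (K2CO3, MeCN, 60 °C) to give 5.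

Step 3. The tribrominated aldehyde ring of 5 is electron-poor, so hydride migration to the benzoic acid may compete with aryl migration. The fallback sets out from 2 and comes back at 7; it moves the oxidation ahead of the coupling, where a free ortho-phenoxide drives the aryl shift. Dakin oxidation of 2 (H2O2, NaOH, H2O/THF, 0 °C → rt, then HCl) gives 3,4,5-tribromobenzene-1,2-diol F4. PivCl/pyridine in CH2Cl2 at 0 °C acylates the unhindered hydroxyl (the one next to C–H, not the one next to C–Br) and gives 3,4,5-tribromo-2-hydroxyphenyl 2,2-dimethylpropanoate F5. Any acyl migration also favours this isomer, which keeps the more acidic, bromine-flanked OH free. Arylation of F5 with iodane 4 (made from 3 as in the first stage of step 2; K2CO3, MeCN, 60 °C) gives 3,4,5-tribromo-2-(3,5-dibromo-2-methoxyphenoxy)phenyl 2,2-dimethylpropanoate F6. LiOH in THF/H2O then removes the pivalate to give 7.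

Step 1 (lowest risk). The second bromine must enter C3 between OH and Br, and ipso-bromodeformylation could compete. The fallback sets out from 1 and comes back at 2; it replaces exhaustive acid-medium substitution by a stepwise sequence with a directed second bromination. NBS (1.0 equiv) in MeCN at rt brominates para to OH and gives 4,5-dibromo-2-hydroxybenzaldehyde F1. Br2/t-BuNH2 in toluene at −78 °C → rt then delivers bromine from the N-bromoamine to the only remaining ortho position of the hydrogen-bonded phenoxide, giving 2.

**Further compounds**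

F1 | step 1 | 4,5-dibromo-2-hydroxybenzaldehyde | O=Cc1cc(Br)c(Br)cc1O
F2 | step 2 | 1,5-dibromo-3-iodo-2-methoxybenzene | COc1c(Br)cc(Br)cc1I
F3 | step 2 | (3,5-dibromo-2-methoxyphenyl)(2,4,6-trimethoxyphenyl)iodonium 4-methylbenzenesulfonate | COc1c(Br)cc(Br)cc1[I+]c1c(OC)cc(OC)cc1OC.Cc1ccc(cc1)S(=O)(=O)[O-]
F4 | step 3 | 3,4,5-tribromobenzene-1,2-diol | Oc1cc(Br)c(Br)c(Br)c1O
F5 | step 3 | 3,4,5-tribromo-2-hydroxyphenyl 2,2-dimethylpropanoate | CC(C)(C)C(=O)Oc1cc(Br)c(Br)c(Br)c1O
F6 | step 3 | 3,4,5-tribromo-2-(3,5-dibromo-2-methoxyphenoxy)phenyl 2,2-dimethylpropanoate | COc1c(Br)cc(Br)cc1Oc1c(OC(=O)C(C)(C)C)cc(Br)c(Br)c1Br
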